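**Strategy.** The depside is cut inside ring A, not at the ester link. In ring A the ester carbon C1 sits between oxygen-bearing C2 and pentyl-bearing C6, which is the C5-carboxylate/C4-alkoxy/C6-alkyl array of a 2-pyrone; only C4 (with its hydroxyl) and C5 are missing. A heat-driven inverse-demand Diels–Alder reaction of such a pyrone, already esterified to ring B, with a bis-silyl ketene acetal adds these two carbons, expels CO2 and aromatizes in one operation. The precursor is the ring B aryl ester of 4-benzyloxy-6-pentyl-2-pyrone-5-carboxylic acid, assembled from an unhindered aryl β-keto ester and malonyl dichloride; three benzyl groups fall in the final hydrogenolysis.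

Key step: step 8

Remark: ring A is the pentyl-bearing ring and ring B the propyl-bearing ring. The target has no stereocentre, so no stereocontrol is required. The ketene acetal 18 is assumed to be best made fresh, because it is moisture-sensitive.

**Step 1**
Reactants: 1 5-propylresorcinol; 2 methoxymagnesium methyl carbonate (MeOMgOCO2Me)
Product: 3 2,4-dihydroxy-6-propylbenzoic acid
Conditions: MeOMgOCO2Me (2 M in DMF), 120 °C; then cold 1 M HCl
Reagents that add atoms: methoxymagnesium methyl carbonate (2), CO[Mg]OC(=O)OC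
Why: Chelation-assisted ortho-carboxylation of a 5-alkylresorcinol by MeOMgOCO2Me (a Kolbe–Schmitt-type substitution) should place CO2H between a hydroxyl and the propyl group, the product being held as a magnesium salicylate until cold acidification.

**Step 2**
Reactants: 3 2,4-dihydroxy-6-propylbenzoic acid; 4 benzyl bromide
Product: 5 benzyl 2,4-dihydroxy-6-propylbenzoate
Conditions: BnBr, KHCO3, DMF, rt
Reagents that add atoms: benzyl bromide (4), BrCc1ccccc1
Why: KHCO3 deprotonates only the carboxylic acid, so SN2 O-alkylation of the carboxylate should give the benzyl ester and leave both phenols free.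

**Step 3**
Reactants: 6 Meldrum's acid; 7 hexanoyl chloride
Product: 8 5-(1-hydroxyhexylidene)-2,2-dimethyl-1,3-dioxane-4,6-dione
Conditions: pyridine, CH2Cl2, 0 °C to rt; then 1 M HCl wash
Reagents that add atoms: hexanoyl chloride (7), CCCCCC(=O)Cl
Why: C-Acylation of Meldrum's acid by an acid chloride with pyridine (Oikawa–Yonemitsu acylation) is general and should give the enolized acyl derivative.

**Step 4**
Reactants: 8 5-(1-hydroxyhexylidene)-2,2-dimethyl-1,3-dioxane-4,6-dione; 5 benzyl 2,4-dihydroxy-6-propylbenzoate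
Product: 10 benzyl 2-hydroxy-4-[(3-oxooctanoyl)oxy]-6-propylbenzoate, via hexanoylketene 9 (not isolated)
Conditions: toluene, 110 °C
Reagents that add atoms: 5-(1-hydroxyhexylidene)-2,2-dimethyl-1,3-dioxane-4,6-dione (8), CCCCCC(O)=C1C(=O)OC(C)(C)OC1=O
Why: Thermolysis of the acyl Meldrum's acid releases acetone and CO2 to give an acylketene, which should be trapped by the free C4 hydroxyl of 5 because the C2 hydroxyl is hydrogen-bonded to the benzyl ester carbonyl (acylketene acylation of a phenol).

**Step 5**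
Reactants: 10 benzyl 2-hydroxy-4-[(3-oxooctanoyl)oxy]-6-propylbenzoate; 11 malonyl dichloride
Product: 12 4-(benzyloxycarbonyl)-3-hydroxy-5-propylphenyl 4-hydroxy-2-oxo-6-pentyl-2H-pyran-5-carboxylate
Conditions: malonyl dichloride (1.1 equiv), ClCH2CH2Cl, rt to 50 °C, N2 sweep
Reagents that add atoms: malonyl dichloride (11), O=C(Cl)CC(=O)Cl
Why: Annulation of a β-keto ester with malonyl dichloride (acylation at the active methylene and lactonization through the ketone enol oxygen) is the standard entry to 4-hydroxy-6-alkyl-2-pyrone-5-carboxylates, and without base the chelated ring B hydroxyl should not compete.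

**Step 6**
Reactants: 12 4-(benzyloxycarbonyl)-3-hydroxy-5-propylphenyl 4-hydroxy-2-oxo-6-pentyl-2H-pyran-5-carboxylate; 13 benzyl alcohol
Product: 14 3-(benzyloxy)-4-(benzyloxycarbonyl)-5-propylphenyl 4-(benzyloxy)-2-oxo-6-pentyl-2H-pyran-5-carboxylate
Conditions: BnOH (2.5 equiv), PPh3, DIAD, THF, 0 °C to rt
Reagents that add atoms: benzyl alcohol (13), OCc1ccccc1
Why: Mitsunobu etherification should alkylate the acidic pyrone hydroxyl on oxygen, avoiding the alkylation at C3 or at the lactone carbonyl oxygen that benzyl halides can cause, and the same neutral conditions should etherify the salicylate-type phenol without endangering the aryl ester.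

**Step 7**
Reactants: 15 trimethylsilyl acetate; 16 chlorotrimethylsilane
Product: 18 1,1-bis(trimethylsilyloxy)ethene, via lithium enolate 17 (not isolated)
Conditions: LiN(i-Pr)2, THF, −78 °C; Me3SiCl, −78 °C to rt; distil
Reagents that add atoms: chlorotrimethylsilane (16), C[Si](C)(C)Cl
Why: O-Silylation of the lithium enolate of a silyl ester at low temperature is the standard preparation of bis-silyl ketene acetals.

**Step 8**
Reactants: 14 3-(benzyloxy)-4-(benzyloxycarbonyl)-5-propylphenyl 4-(benzyloxy)-2-oxo-6-pentyl-2H-pyran-5-carboxylate; 18 1,1-bis(trimethylsilyloxy)ethene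
Product: 22 benzyl 2-(benzyloxy)-4-{[2-(benzyloxy)-4-hydroxy-6-pentylbenzoyl]oxy}-6-propylbenzoate, via bridged lactone cycloadduct 19 (not isolated), via bis(silyloxy)cyclohexadiene 20 (not isolated), via aryl trimethylsilyl ether 21 (not isolated)
Conditions: 18 (5 equiv), toluene, sealed tube, 120 °C; then 1 M HCl, THF, rt
Reagents that add atoms: 1,1-bis(trimethylsilyloxy)ethene (18), C=C(O[Si](C)(C)C)O[Si](C)(C)C
Why: The electron-poor pyrone diene (C3=C4–C5=C6) is attacked at C6, the β-carbon of the 5-ester and the vinylogous terminus of the lactone carbonyl, by the nucleophilic CH2 of 18 while the acetal carbon bonds to C3, either in a concerted asynchronous inverse-demand (4+2) cycloaddition or by Michael addition followed by 6-exo-trig closure of the dienolate onto the silyloxocarbenium ion. The bridged lactone 19 then loses CO2 by retro-Diels–Alder reaction and diene 20 eliminates trimethylsilanol, so ring A is closed as a benzene ring by an intermolecular (4+2) annulation that forms its C3–C4 and C5–C6 bonds. The closest known reaction type is the cycloaddition of 2-pyrone-5-carboxylates with ketene acetals and enol ethers, which gives 4-oxygenated benzoates after decarboxylation. No stereocentre survives, because both bridgeheads of 19 become aromatic carbons. Only regioselectivity is needed, and the matched polarization of the two partners should secure it; the aryl ester restores some of the acceptor strength that the 4-benzyloxy and 6-pentyl groups take away, hence heat and excess 18. Mild acid on work-up should cleave the silyl ether 21 to the free C4 phenol of ring A.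

**Step 9**
Reactants: 22 benzyl 2-(benzyloxy)-4-{[2-(benzyloxy)-4-hydroxy-6-pentylbenzoyl]oxy}-6-propylbenzoate
Product: 23 4-[(2,4-dihydroxy-6-pentylbenzoyl)oxy]-2-hydroxy-6-propylbenzoic acid
Conditions: H2 (1 atm), 10% Pd/C, EtOAc, rt
Reagents that add atoms: none
Why: Catalytic hydrogenolysis should cleave the two benzyl ethers and the benzyl ester at room temperature without touching the hindered depside ester.

**Compound list**

1 | 5-propylresorcinol (5-propylbenzene-1,3-diol) | CCCc1cc(O)cc(O)c1 | starting material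
2 | methoxymagnesium methyl carbonate, MeOMgOCO2Me | CO[Mg]OC(=O)OC | starting material
3 | 2,4-dihydroxy-6-propylbenzoic acid | CCCc1cc(O)cc(O)c1C(=O)O | intermediate
4 | benzyl bromide | BrCc1ccccc1 | starting material
5 | benzyl 2,4-dihydroxy-6-propylbenzoate | CCCc1cc(O)cc(O)c1C(=O)OCc1ccccc1 | intermediate
6 | Meldrum's acid (2,2-dimethyl-1,3-dioxane-4,6-dione) | CC1(C)OC(=O)CC(=O)O1 | starting material
7 | hexanoyl chloride | CCCCCC(=O)Cl | starting material
8 | 5-(1-hydroxyhexylidene)-2,2-dimethyl-1,3-dioxane-4,6-dione | CCCCCC(O)=C1C(=O)OC(C)(C)OC1=O | intermediate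
9 | hexanoylketene (3-oxooct-1-en-1-one) | CCCCCC(=O)C=C=O | intermediate
10 | benzyl 2-hydroxy-4-[(3-oxooctanoyl)oxy]-6-propylbenzoate | CCCCCC(=O)CC(=O)Oc1cc(O)c(C(=O)OCc2ccccc2)c(CCC)c1 | intermediate
11 | malonyl dichloride | O=C(Cl)CC(=O)Cl | starting material
12 | 4-(benzyloxycarbonyl)-3-hydroxy-5-propylphenyl 4-hydroxy-2-oxo-6-pentyl-2H-pyran-5-carboxylate | CCCCCc1oc(=O)cc(O)c1C(=O)Oc1cc(O)c(C(=O)OCc2ccccc2)c(CCC)c1 | intermediate
13 | benzyl alcohol | OCc1ccccc1 | starting material
14 | 3-(benzyloxy)-4-(benzyloxycarbonyl)-5-propylphenyl 4-(benzyloxy)-2-oxo-6-pentyl-2H-pyran-5-carboxylate | CCCCCc1oc(=O)cc(OCc2ccccc2)c1C(=O)Oc1cc(OCc2ccccc2)c(C(=O)OCc2ccccc2)c(CCC)c1 | intermediate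
15 | trimethylsilyl acetate | CC(=O)O[Si](C)(C)C | starting material
16 | chlorotrimethylsilane | C[Si](C)(C)Cl | starting material
17 | lithium 1-(trimethylsilyloxy)ethenolate | [Li+].[O-]C(=C)O[Si](C)(C)C | intermediate
18 | 1,1-bis(trimethylsilyloxy)ethene | C=C(O[Si](C)(C)C)O[Si](C)(C)C | intermediate
19 | 3-(benzyloxy)-4-(benzyloxycarbonyl)-5-propylphenyl 5-(benzyloxy)-3-oxo-1-pentyl-8,8-bis(trimethylsilyloxy)-2-oxabicyclo[2.2.2]oct-5-ene-6-carboxylate (racemic; bridgeheads fixed relative to each other by the bicycle) | CCCCCC12CC(O[Si](C)(C)C)(O[Si](C)(C)C)C(C(=O)O1)C(OCc1ccccc1)=C2C(=O)Oc1cc(OCc2ccccc2)c(C(=O)OCc2ccccc2)c(CCC)c1 | intermediate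
20 | 3-(benzyloxy)-4-(benzyloxycarbonyl)-5-propylphenyl 6-(benzyloxy)-2-pentyl-4,4-bis(trimethylsilyloxy)cyclohexa-1,5-diene-1-carboxylate | CCCCCC1=C(C(=O)Oc2cc(OCc3ccccc3)c(C(=O)OCc3ccccc3)c(CCC)c2)C(OCc2ccccc2)=CC(O[Si](C)(C)C)(O[Si](C)(C)C)C1 | intermediate
21 | benzyl 2-(benzyloxy)-4-({2-(benzyloxy)-6-pentyl-4-[(trimethylsilyl)oxy]benzoyl}oxy)-6-propylbenzoate | CCCCCc1cc(O[Si](C)(C)C)cc(OCc2ccccc2)c1C(=O)Oc1cc(OCc2ccccc2)c(C(=O)OCc2ccccc2)c(CCC)c1 | intermediate
22 | benzyl 2-(benzyloxy)-4-{[2-(benzyloxy)-4-hydroxy-6-pentylbenzoyl]oxy}-6-propylbenzoate | CCCCCc1cc(O)cc(OCc2ccccc2)c1C(=O)Oc1cc(OCc2ccccc2)c(C(=O)OCc2ccccc2)c(CCC)c1 | intermediate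
23 | 4-[(2,4-dihydroxy-6-pentylbenzoyl)oxy]-2-hydroxy-6-propylbenzoic acid | CCCCCc1cc(O)cc(O)c1C(=O)Oc1cc(O)c(C(=O)O)c(CCC)c1 | target

**Step count and risks**

Total step count: 9. Longest linear sequence: 7 steps (steps 1, 2, 4, 5, 6, 8, 9). Steps 3 and 7 are side branches.

Steps most likely to fail:

1. Step 8. The ketene acetal may stop at conjugate addition with silyl transfer, or decompose thermally before the hindered, donor-substituted diene reacts, so that ring A never closes. The fallback brings ring A in intact by classical depside esterification; it sets out from compound 5 and comes back to the route at compound 23. Commercial 5-pentylresorcinol (CCCCCc1cc(O)cc(O)c1) would be formylated under Vilsmeier–Haack conditions (POCl3, DMF) to 2,4-dihydroxy-6-pentylbenzaldehyde F1. Benzylation (BnBr, K2CO3, DMF) would give 2,4-bis(benzyloxy)-6-pentylbenzaldehyde F2, and Pinnick oxidation (NaClO2, NaH2PO4, 2-methyl-2-butene, t-BuOH/H2O) would give 2,4-bis(benzyloxy)-6-pentylbenzoic acid F3. Condensation of F3 with 5 through the mixed trifluoroacetic anhydride ((CF3CO)2O, toluene, rt) should acylate the unchelated C4 hydroxyl and give benzyl 4-{[2,4-bis(benzyloxy)-6-pentylbenzoyl]oxy}-2-hydroxy-6-propylbenzoate F4. Hydrogenolysis (H2, Pd/C, EtOAc) would then give 23.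

2. Step 5. The chelated ring B hydroxyl may be acylated by the diacid chloride, or the hydroxypyrone may undergo a second annulation with excess reagent, giving oligomeric malonates. The fallback masks the ring B hydroxyl before the annulation; it sets out from compound 5 and comes back at compound 14. Selective silylation of the unchelated hydroxyl (t-BuMe2SiCl, imidazole, CH2Cl2, 0 °C) would give benzyl 4-[(tert-butyldimethylsilyl)oxy]-2-hydroxy-6-propylbenzoate F5. Mitsunobu benzylation (BnOH, PPh3, DIAD, THF) would give benzyl 2-(benzyloxy)-4-[(tert-butyldimethylsilyl)oxy]-6-propylbenzoate F6, and desilylation (Bu4NF, AcOH, THF, 0 °C) would give benzyl 2-(benzyloxy)-4-hydroxy-6-propylbenzoate F7. Heating F7 with 8 in toluene would give benzyl 2-(benzyloxy)-4-[(3-oxooctanoyl)oxy]-6-propylbenzoate F8. Malonyl dichloride, now without any free phenol, would give 3-(benzyloxy)-4-(benzyloxycarbonyl)-5-propylphenyl 4-hydroxy-2-oxo-6-pentyl-2H-pyran-5-carboxylate F9, and a single Mitsunobu benzylation of the pyrone hydroxyl (BnOH, PPh3, DIAD) would give 14.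

3. Step 6. Etherification of the chelated ring B hydroxyl may remain incomplete under redox-condensation conditions, leaving mixtures that are hard to free from phosphine oxide. The fallback splits the double etherification into two operations of different type; it sets out from compound 12 and comes back at compound 14. One equivalent of BnOH/PPh3/DIAD should react only at the far more acidic pyrone hydroxyl and give 4-(benzyloxycarbonyl)-3-hydroxy-5-propylphenyl 4-(benzyloxy)-2-oxo-6-pentyl-2H-pyran-5-carboxylate F10. With the ambident pyrone oxygen capped, Williamson etherification of the remaining phenol (BnBr, K2CO3, acetone, 50 °C) would give 14.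

**Further compounds**

F1 | step 8 | 2,4-dihydroxy-6-pentylbenzaldehyde | CCCCCc1cc(O)cc(O)c1C=O
F2 | step 8 | 2,4-bis(benzyloxy)-6-pentylbenzaldehyde | CCCCCc1cc(OCc2ccccc2)cc(OCc2ccccc2)c1C=O
F3 | step 8 | 2,4-bis(benzyloxy)-6-pentylbenzoic acid | CCCCCc1cc(OCc2ccccc2)cc(OCc2ccccc2)c1C(=O)O
F4 | step 8 | benzyl 4-{[2,4-bis(benzyloxy)-6-pentylbenzoyl]oxy}-2-hydroxy-6-propylbenzoate | CCCCCc1cc(OCc2ccccc2)cc(OCc2ccccc2)c1C(=O)Oc1cc(O)c(C(=O)OCc2ccccc2)c(CCC)c1
F5 | step 5 | benzyl 4-[(tert-butyldimethylsilyl)oxy]-2-hydroxy-6-propylbenzoate | CCCc1cc(O[Si](C)(C)C(C)(C)C)cc(O)c1C(=O)OCc1ccccc1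
F6 | step 5 | benzyl 2-(benzyloxy)-4-[(tert-butyldimethylsilyl)oxy]-6-propylbenzoate | CCCc1cc(O[Si](C)(C)C(C)(C)C)cc(OCc2ccccc2)c1C(=O)OCc1ccccc1
F7 | step 5 | benzyl 2-(benzyloxy)-4-hydroxy-6-propylbenzoate | CCCc1cc(O)cc(OCc2ccccc2)c1C(=O)OCc1ccccc1
F8 | step 5 | benzyl 2-(benzyloxy)-4-[(3-oxooctanoyl)oxy]-6-propylbenzoate | CCCCCC(=O)CC(=O)Oc1cc(OCc2ccccc2)c(C(=O)OCc2ccccc2)c(CCC)c1
F9 | step 5 | 3-(benzyloxy)-4-(benzyloxycarbonyl)-5-propylphenyl 4-hydroxy-2-oxo-6-pentyl-2H-pyran-5-carboxylate | CCCCCc1oc(=O)cc(O)c1C(=O)Oc1cc(OCc2ccccc2)c(C(=O)OCc2ccccc2)c(CCC)c1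
F10 | step 6 | 4-(benzyloxycarbonyl)-3-hydroxy-5-propylphenyl 4-(benzyloxy)-2-oxo-6-pentyl-2H-pyran-5-carboxylate | CCCCCc1oc(=O)cc(OCc2ccccc2)c1C(=O)Oc1cc(O)c(C(=O)OCc2ccccc2)c(CCC)c1
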